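TBS = tert-butyldimethylsilyl.
Reading of the target, used throughout: C2 is R and C3 is S, so the isopropenyl and acyloxy groups are trans on the dihydrofuran. The butenoate is Z, with CH3 cis to the ester C=O. Commercial crotonaldehyde is taken as the E isomer.

## Retrosynthetic overview
1. Target ⇒ final acetylation and desilylation ⇒ C3–O acyl bond: trans-alcohol 21 plus (Z)-acid 28. The acid comes from crotonaldehyde via (Z)-2-iodobutenol, then Li and CO2, so the geometry is fixed at the iodide.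
2. 21 ⇒ aryl bromide 17 (Br is the latent acetyl group); isopropenyl ⇒ methyl ketone 16 ⇒ Weinreb amide 14.
3. The dihydrofuran is the only ring built. It closes at O1–C2 by phenoxide SN2 with inversion on the α-chloro amide 12; the benzene ring is bought.
4. C2–C3 ⇒ intermolecular Evans boron aldol of chloroacetyl imide 7 with aldehyde 3. This sets C3 directly and C2 after the inversion.
5. 3 ⇒ 2-hydroxy-4-methoxybenzaldehyde 1 (bromination, silylation).

## Route

Step 1
Reactants: 1 2-hydroxy-4-methoxybenzaldehyde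
Product: 2 5-bromo-2-hydroxy-4-methoxybenzaldehyde
Conditions: Br2 (1.05 equiv), CH2Cl2, 0 °C → rt
Reagents that add atoms: bromine, BrBr
Why: In this electrophilic aromatic bromination C5 is para to OH, ortho to OMe and meta to CHO, while C3 is flanked on both sides, so only the 5-bromide forms and serves as placeholder for the acetyl group.

Step 2
Reactants: 2 5-bromo-2-hydroxy-4-methoxybenzaldehyde
Product: 3 5-bromo-2-(TBS-oxy)-4-methoxybenzaldehyde
Conditions: TBSCl, imidazole, DMF, rt
Reagents that add atoms: tert-butyldimethylsilyl chloride, CC(C)(C)[Si](C)(C)Cl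
Why: Silyl ether formation masks the acidic phenol for the boron aldol, and the aryl silyl ether can later be released selectively by fluoride.

Step 3
Reactants: 4 (R)-4-benzyl-1,3-oxazolidin-2-one; 5 chloroacetyl chloride
Product: 7 (R)-4-benzyl-3-(2-chloroacetyl)-1,3-oxazolidin-2-one, via N-lithio oxazolidinone 6 (not isolated)
Conditions: n-BuLi (1.0 equiv), THF, −78 °C; then 5, −78 → 0 °C
Reagents that add atoms: none
Why: N-acylation of the lithiated Evans auxiliary with the acid chloride is standard and leaves the auxiliary stereocentre untouched.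

Step 4 (key C–C bond)
Reactants: 7 (R)-4-benzyl-3-(2-chloroacetyl)-1,3-oxazolidin-2-one; 3 5-bromo-2-(TBS-oxy)-4-methoxybenzaldehyde
Product: 10 (R)-4-benzyl-3-[(2R,3S)-3-(5-bromo-2-TBS-oxy-4-methoxyphenyl)-2-chloro-3-hydroxypropanoyl]oxazolidin-2-one, via (Z)-boron enolate 8 (not isolated), via boron aldolate 9 (not isolated)
Conditions: Bu2BOTf (1.1 equiv), Et3N (1.3 equiv), Et2O, −78 → 0 °C; 3, −78 → 0 °C; then pH 7 buffer, MeOH, 30% H2O2, 0 °C; minor isomers removed by chromatography
Reagents that add atoms: none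
Why: In this intermolecular Evans syn aldol the (Z)-boron enolate reacts through a closed Zimmerman–Traxler chair on the face away from the benzyl group of the (R)-auxiliary, which gives the syn chlorohydrin and sets C3 as S and C2 as R.

Step 5
Reactants: 10 aldol adduct
Product: 11 (2R,3S)-3-(5-bromo-2-TBS-oxy-4-methoxyphenyl)-2-chloro-3-hydroxy-N-methoxy-N-methylpropanamide
Conditions: MeONHMe·HCl (3 equiv), AlMe3 (3 equiv), CH2Cl2, −10 °C → rt; aq. Rochelle salt
Reagents that add atoms: N,O-dimethylhydroxylamine hydrochloride, CNOC.Cl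
Why: Weinreb transamination, assisted by the free β-hydroxyl, removes the auxiliary without touching C–Cl or either stereocentre and leaves a carbonyl too unreactive for later acyl attack by the phenoxide.

Step 6
Reactants: 11 chlorohydrin Weinreb amide
Product: 12 (2R,3S)-3-(5-bromo-2-TBS-oxy-4-methoxyphenyl)-2-chloro-3-(TBS-oxy)-N-methoxy-N-methylpropanamide
Conditions: TBSOTf (1.3 equiv), 2,6-lutidine (2 equiv), CH2Cl2, −78 → 0 °C
Reagents that add atoms: tert-butyldimethylsilyl triflate, CC(C)(C)[Si](C)(C)OS(=O)(=O)C(F)(F)F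
Why: O-silylation of the carbinol shuts off retro-aldol cleavage and Darzens-type epoxide closure before any base is applied.

Step 7 (ring closure)
Reactants: 12 bis-silyl chloro amide
Product: 14 (2S,3S)-5-bromo-3-(TBS-oxy)-N,6-dimethoxy-N-methyl-2,3-dihydrobenzofuran-2-carboxamide (trans), via tetrabutylammonium phenoxide 13 (not isolated)
Conditions: TBAF (1.05 equiv), THF, 0 °C → rt
Reagents that add atoms: none
Why: Fluoride cleaves the aryl silyl ether far faster than the alkyl one, and the phenoxide closes the ring by a 5-exo-tet intramolecular Williamson SN2 at the activated α-chloro amide carbon with inversion (2R-Cl → 2S-O), which turns the syn chlorohydrin into the trans ring, also the more stable isomer.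

Step 8
Reactants: 14 trans Weinreb amide
Product: 16 1-[(2S,3S)-5-bromo-3-(TBS-oxy)-6-methoxy-2,3-dihydrobenzofuran-2-yl]ethanone, via bromomagnesium hemiaminal 15 (not isolated)
Conditions: MeMgBr (1.5 equiv), THF, −78 → 0 °C; cold pH 7 buffer; short Et3N-deactivated silica plug, used at once
Reagents that add atoms: methylmagnesium bromide, C[Mg]Br
Why: In the Weinreb ketone synthesis the chelated tetrahedral adduct stops addition at the ketone, ArBr and OTBS are inert, and any C2 enolisation would only return the favoured trans isomer because C3 is fixed.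

Step 9
Reactants: 16 methyl ketone
Product: 17 (2R,3S)-5-bromo-3-(TBS-oxy)-6-methoxy-2-(prop-1-en-2-yl)-2,3-dihydrobenzofuran
Conditions: Cp2TiMe2 (2.5 equiv), toluene, 70 °C, dark
Reagents that add atoms: dimethyltitanocene, [CH3-].[CH3-].c1cc[cH-]c1.c1cc[cH-]c1.[Ti+4]
Why: Petasis methylenation uses the non-basic carbene Cp2Ti=CH2, which avoids the enolisation and β-silyloxide loss that would aromatise to a benzofuran; the C2 descriptor changes from S to R only through CIP ranking.

Step 10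
Reactants: 17 aryl bromide
Product: 20 1-[(2R,3S)-3-(TBS-oxy)-6-methoxy-2-(prop-1-en-2-yl)-2,3-dihydrobenzofuran-5-yl]ethanone, via aryllithium 18 (not isolated), via lithium hemiaminal 19 (not isolated)
Conditions: n-BuLi (1.05 equiv), THF, −78 °C, 15 min; MeC(O)N(OMe)Me (2 equiv), −78 → 0 °C; pH 7 buffer
Reagents that add atoms: N-methoxy-N-methylacetamide, CC(=O)N(C)OC
Why: Fast Br–Li exchange gives an aryllithium stabilised by the ortho OMe, and acylation with the Weinreb acetamide stops at the ketone; no palladium is used, so the allylic aryl ether bond O1–C2 cannot ionise.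

Step 11
Reactants: 20 silyl ether
Product: 21 1-[(2R,3S)-3-hydroxy-6-methoxy-2-(prop-1-en-2-yl)-2,3-dihydrobenzofuran-5-yl]ethanone
Conditions: TBAF/AcOH (1:1, 1.5 equiv), THF, 0 °C → rt
Reagents that add atoms: none
Why: Buffered fluoride desilylation breaks only the Si–O bond, so C3 keeps its configuration and neither acid nor strong base is present to dehydrate the benzylic alcohol.

Step 12
Reactants: 22 (E)-crotonaldehyde
Product: 23 (Z)-2-iodobut-2-enal
Conditions: I2, K2CO3, DMAP (20 mol%), THF/H2O 1:1, rt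
Reagents that add atoms: iodine, II
Why: Baylis–Hillman-type α-iodination (DMAP addition, iodination of the enolate, elimination) gives the Z isomer with CH3 cis to I, and this fixes the side-chain geometry.

Step 13
Reactants: 23 (Z)-2-iodobut-2-enal
Product: 24 (Z)-2-iodobut-2-en-1-ol
Conditions: NaBH4, MeOH, 0 °C
Reagents that add atoms: none
Why: Borohydride 1,2-reduction of the aldehyde leaves the vinyl iodide and its geometry untouched.

Step 14
Reactants: 24 (Z)-2-iodobut-2-en-1-ol
Product: 25 (Z)-tert-butyl[(2-iodobut-2-en-1-yl)oxy]dimethylsilane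
Conditions: TBSCl, imidazole, CH2Cl2, rt
Reagents that add atoms: tert-butyldimethylsilyl chloride, CC(C)(C)[Si](C)(C)Cl
Why: Silylation gives an allylic oxygen substituent that, unlike acetate, is no leaving group for SN2′ chemistry during lithiation and the later acyl activation.

Step 15
Reactants: 25 vinyl iodide
Product: 28 (Z)-2-[(TBS-oxy)methyl]but-2-enoic acid, via vinyllithium 26 (not isolated), via lithium carboxylate 27 (not isolated)
Conditions: t-BuLi (2.1 equiv), Et2O, −78 °C, 30 min; dry CO2, −78 → 0 °C; cold 1 M HCl to pH 3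
Reagents that add atoms: carbon dioxide, O=C=O
Why: I–Li exchange and carboxylation both proceed with retention at the sp2 carbon, and the alkenyllithium is configurationally stable at −78 °C, so CO2H takes the place of I, cis to CH3.

Step 16
Reactants: 28 (Z)-2-[(TBS-oxy)methyl]but-2-enoic acid; 21 trans alcohol
Product: 30 (2R,3S)-5-acetyl-6-methoxy-2-(prop-1-en-2-yl)-2,3-dihydrobenzofuran-3-yl (Z)-2-[(TBS-oxy)methyl]but-2-enoate, via Yamaguchi mixed anhydride 29 (not isolated)
Conditions: 28 (2.5 equiv), 2,4,6-Cl3C6H2COCl (2.5 equiv), Et3N (3 equiv), toluene, rt, 2 h; then 21, toluene, 75 °C, no DMAP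
Reagents that add atoms: none
Why: DMAP-free Yamaguchi esterification, the protocol used for angelates, avoids the nucleophile-induced Z → E isomerisation, and because only the acyl–O bond is formed, C3 is retained.

Step 17
Reactants: 30 silyl-protected ester
Product: 31 (2R,3S)-5-acetyl-6-methoxy-2-(prop-1-en-2-yl)-2,3-dihydrobenzofuran-3-yl (Z)-2-(hydroxymethyl)but-2-enoate
Conditions: HF·pyridine, pyridine/THF, 0 °C → rt
Reagents that add atoms: none
Why: Pyridine-buffered HF removes the primary silyl ether without the basic conditions that could transesterify or eliminate the benzylic ester.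

Step 18
Reactants: 31 hydroxymethyl ester
Product: 32 target, (2R,3S)-5-acetyl-6-methoxy-2-(prop-1-en-2-yl)-2,3-dihydrobenzofuran-3-yl (Z)-2-(acetoxymethyl)but-2-enoate
Conditions: Ac2O, pyridine, CH2Cl2, 0 °C → rt
Reagents that add atoms: acetic anhydride, CC(=O)OC(C)=O
Why: Acetylation of the only free, primary hydroxyl under mild pyridine conditions touches neither the stereocentres nor the Z alkene.

## Compound list
1 | 2-hydroxy-4-methoxybenzaldehyde | COc1ccc(C=O)c(O)c1 | starting material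
2 | 5-bromo-2-hydroxy-4-methoxybenzaldehyde | COc1cc(O)c(C=O)cc1Br | intermediate
3 | 5-bromo-2-(TBS-oxy)-4-methoxybenzaldehyde | COc1cc(O[Si](C)(C)C(C)(C)C)c(C=O)cc1Br | intermediate
4 | (R)-4-benzyl-1,3-oxazolidin-2-one | O=C1N[C@H](Cc2ccccc2)CO1 | starting material
5 | chloroacetyl chloride | ClCC(=O)Cl | starting material
6 | N-lithio-(R)-4-benzyloxazolidin-2-one (not isolated) | [Li]N1[C@H](Cc2ccccc2)COC1=O | intermediate
7 | (R)-4-benzyl-3-(2-chloroacetyl)-1,3-oxazolidin-2-one | ClCC(=O)N1[C@H](Cc2ccccc2)COC1=O | intermediate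
8 | (Z)-dibutylboron enolate of 7 (not isolated) | Cl/C=C(\OB(CCCC)CCCC)N1[C@H](Cc2ccccc2)COC1=O | intermediate
9 | dibutylboron aldolate (not isolated) | O=C([C@H](Cl)[C@@H](OB(CCCC)CCCC)c1cc(Br)c(OC)cc1O[Si](C)(C)C(C)(C)C)N1[C@H](Cc2ccccc2)COC1=O | intermediate
10 | (2R,3S) syn chlorohydrin imide | O=C([C@H](Cl)[C@@H](O)c1cc(Br)c(OC)cc1O[Si](C)(C)C(C)(C)C)N1[C@H](Cc2ccccc2)COC1=O | intermediate
11 | (2R,3S) chlorohydrin Weinreb amide | CON(C)C(=O)[C@H](Cl)[C@@H](O)c1cc(Br)c(OC)cc1O[Si](C)(C)C(C)(C)C | intermediate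
12 | (2R,3S) bis-TBS chloro Weinreb amide | CON(C)C(=O)[C@H](Cl)[C@@H](O[Si](C)(C)C(C)(C)C)c1cc(Br)c(OC)cc1O[Si](C)(C)C(C)(C)C | intermediate
13 | tetrabutylammonium phenoxide (not isolated) | CON(C)C(=O)[C@H](Cl)[C@@H](O[Si](C)(C)C(C)(C)C)c1cc(Br)c(OC)cc1[O-].CCCC[N+](CCCC)(CCCC)CCCC | intermediate
14 | (2S,3S)-trans-5-bromo-3-(TBS-oxy)-N,6-dimethoxy-N-methyl-2,3-dihydrobenzofuran-2-carboxamide | CON(C)C(=O)[C@H]1Oc2cc(OC)c(Br)cc2[C@@H]1O[Si](C)(C)C(C)(C)C | intermediate
15 | bromomagnesium hemiaminal (not isolated) | CON(C)C(C)(O[Mg]Br)[C@H]1Oc2cc(OC)c(Br)cc2[C@@H]1O[Si](C)(C)C(C)(C)C | intermediate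
16 | 1-[(2S,3S)-5-bromo-3-(TBS-oxy)-6-methoxy-2,3-dihydrobenzofuran-2-yl]ethanone | CC(=O)[C@H]1Oc2cc(OC)c(Br)cc2[C@@H]1O[Si](C)(C)C(C)(C)C | intermediate
17 | (2R,3S)-5-bromo-3-(TBS-oxy)-6-methoxy-2-(prop-1-en-2-yl)-2,3-dihydrobenzofuran | C=C(C)[C@H]1Oc2cc(OC)c(Br)cc2[C@@H]1O[Si](C)(C)C(C)(C)C | intermediate
18 | C5 aryllithium (not isolated) | C=C(C)[C@H]1Oc2cc(OC)c([Li])cc2[C@@H]1O[Si](C)(C)C(C)(C)C | intermediate
19 | lithium hemiaminal (not isolated) | C=C(C)[C@H]1Oc2cc(OC)c(C(C)(O[Li])N(C)OC)cc2[C@@H]1O[Si](C)(C)C(C)(C)C | intermediate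
20 | 1-[(2R,3S)-3-(TBS-oxy)-6-methoxy-2-(prop-1-en-2-yl)-2,3-dihydrobenzofuran-5-yl]ethanone | C=C(C)[C@H]1Oc2cc(OC)c(C(C)=O)cc2[C@@H]1O[Si](C)(C)C(C)(C)C | intermediate
21 | 1-[(2R,3S)-3-hydroxy-6-methoxy-2-(prop-1-en-2-yl)-2,3-dihydrobenzofuran-5-yl]ethanone | C=C(C)[C@H]1Oc2cc(OC)c(C(C)=O)cc2[C@@H]1O | intermediate
22 | (E)-crotonaldehyde | C/C=C/C=O | starting material
23 | (Z)-2-iodobut-2-enal | C/C=C(\I)C=O | intermediate
24 | (Z)-2-iodobut-2-en-1-ol | C/C=C(\I)CO | intermediate
25 | (Z)-tert-butyl[(2-iodobut-2-en-1-yl)oxy]dimethylsilane | C/C=C(\I)CO[Si](C)(C)C(C)(C)C | intermediate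
26 | vinyllithium, CH3 cis to Li (not isolated) | C/C=C(\[Li])CO[Si](C)(C)C(C)(C)C | intermediate
27 | lithium (Z)-2-[(TBS-oxy)methyl]but-2-enoate (not isolated) | C/C=C(\C(=O)[O-])CO[Si](C)(C)C(C)(C)C.[Li+] | intermediate
28 | (Z)-2-[(TBS-oxy)methyl]but-2-enoic acid | C/C=C(\C(=O)O)CO[Si](C)(C)C(C)(C)C | intermediate
29 | mixed anhydride of 28 with 2,4,6-trichlorobenzoic acid (not isolated) | C/C=C(\C(=O)OC(=O)c1c(Cl)cc(Cl)cc1Cl)CO[Si](C)(C)C(C)(C)C | intermediate
30 | (2R,3S)-core (Z)-2-[(TBS-oxy)methyl]but-2-enoate | C=C(C)[C@H]1Oc2cc(OC)c(C(C)=O)cc2[C@@H]1OC(=O)/C(=C\C)CO[Si](C)(C)C(C)(C)C | intermediate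
31 | (2R,3S)-core (Z)-2-(hydroxymethyl)but-2-enoate | C=C(C)[C@H]1Oc2cc(OC)c(C(C)=O)cc2[C@@H]1OC(=O)/C(=C\C)CO | intermediate
32 | CNP0221694.1 | C=C(C)[C@H]1Oc2cc(OC)c(C(C)=O)cc2[C@@H]1OC(=O)/C(=C\C)COC(C)=O | target

## Count and risks
Total steps: 18. Longest linear sequence: 13 (steps 1, 2, 4–11, 16–18).

**Step 7, ring closure.** The risks are slow displacement next to the bulky silyl ether and scrambling of C2 by chloride exchange.

- The fallback makes the O1–C2 bond by an intramolecular Mitsunobu reaction on an α-hydroxy amide instead of displacing a halide. It sets out from 3 and 4.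
- Compound 4 is N-acylated with the pivaloyl mixed anhydride of commercial (4-methoxybenzyloxy)acetic acid to give (R)-4-benzyl-3-[(4-methoxybenzyloxy)acetyl]oxazolidin-2-one F1.
- The same Bu2BOTf/Et3N aldol with 3 gives the syn (2R,3S) glycolate adduct F2.
- AlMe3/MeONHMe·HCl gives the Weinreb amide F3, and TBSOTf/2,6-lutidine gives the bis-silyl ether F4.
- DDQ in CH2Cl2/pH 7 buffer removes the PMB group to give the α-hydroxy amide F5.
- KHF2 in MeOH frees only the phenol to give the hydroxy phenol F6.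
- PPh3/DIAD in THF then closes the ring with inversion at C2, and the route is rejoined at 14.

**Step 9, methylenation of the elimination-prone ketone.** The risks are incomplete reaction and aromatisation on heating.

- The fallback is a Peterson olefination and sets out from 16.
- The non-basic organocerium reagent from TMSCH2Li and CeCl3 (THF, −78 °C) adds to the ketone to give the tertiary β-hydroxysilane F7.
- No carbonyl group is left in F7, so KH in THF at 0 °C can trigger the regiospecific syn elimination, which can only give the terminal alkene. The route is rejoined at 17.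

**Step 16, hindered and isomerisation-prone esterification.** The risks are low conversion, Z → E drift and thermal loss of the benzylic oxygen.

- The fallback activates the nucleophile instead of heating a neutral alcohol. It sets out from 28 and 21.
- Acid 28 with DCC (0.5 equiv, CH2Cl2) gives the symmetrical anhydride F8.
- Alcohol 21 with LiHMDS (1.0 equiv, THF, −78 °C) gives the lithium alkoxide F9.
- F9 is acylated by F8 at −78 → 0 °C with no nucleophilic catalyst present. The route is rejoined at 30.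

## Further compounds
F1 | step 7 | (R)-4-benzyl-3-[(4-methoxybenzyloxy)acetyl]oxazolidin-2-one | COc1ccc(COCC(=O)N2[C@H](Cc3ccccc3)COC2=O)cc1
F2 | step 7 | (R)-4-benzyl-3-[(2R,3S)-3-(5-bromo-2-TBS-oxy-4-methoxyphenyl)-3-hydroxy-2-(4-methoxybenzyloxy)propanoyl]oxazolidin-2-one | O=C([C@H](OCc1ccc(OC)cc1)[C@@H](O)c1cc(Br)c(OC)cc1O[Si](C)(C)C(C)(C)C)N1[C@H](Cc2ccccc2)COC1=O
F3 | step 7 | (2R,3S)-3-(5-bromo-2-TBS-oxy-4-methoxyphenyl)-3-hydroxy-N-methoxy-2-(4-methoxybenzyloxy)-N-methylpropanamide | CON(C)C(=O)[C@H](OCc1ccc(OC)cc1)[C@@H](O)c1cc(Br)c(OC)cc1O[Si](C)(C)C(C)(C)C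
F4 | step 7 | 3-O-TBS ether of F3 | CON(C)C(=O)[C@H](OCc1ccc(OC)cc1)[C@@H](O[Si](C)(C)C(C)(C)C)c1cc(Br)c(OC)cc1O[Si](C)(C)C(C)(C)C
F5 | step 7 | (2R,3S)-3-(5-bromo-2-TBS-oxy-4-methoxyphenyl)-2-hydroxy-3-(TBS-oxy)-N-methoxy-N-methylpropanamide | CON(C)C(=O)[C@H](O)[C@@H](O[Si](C)(C)C(C)(C)C)c1cc(Br)c(OC)cc1O[Si](C)(C)C(C)(C)C
F6 | step 7 | (2R,3S)-3-(5-bromo-2-hydroxy-4-methoxyphenyl)-2-hydroxy-3-(TBS-oxy)-N-methoxy-N-methylpropanamide | CON(C)C(=O)[C@H](O)[C@@H](O[Si](C)(C)C(C)(C)C)c1cc(Br)c(OC)cc1O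
F7 | step 9 | 2-[(2S,3S)-5-bromo-3-(TBS-oxy)-6-methoxy-2,3-dihydrobenzofuran-2-yl]-1-(trimethylsilyl)propan-2-ol | C[Si](C)(C)CC(C)(O)[C@H]1Oc2cc(OC)c(Br)cc2[C@@H]1O[Si](C)(C)C(C)(C)C
F8 | step 16 | (Z,Z)-2-[(TBS-oxy)methyl]but-2-enoic anhydride | C/C=C(\C(=O)OC(=O)/C(=C\C)CO[Si](C)(C)C(C)(C)C)CO[Si](C)(C)C(C)(C)C
F9 | step 16 | lithium alkoxide of 21 | C=C(C)[C@H]1Oc2cc(OC)c(C(C)=O)cc2[C@@H]1O[Li]
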